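**Retrosynthetic overview**

1. Ring locants used throughout: C1 = O–CH of the α-methylene lactone; C2=C3 ring olefin (C3 bears CH2OH); C4, C5 = CH2; C6 = CH–O-isobutyryl; C7=C8 = butenolide C=C (C7 bears the lactone C=O); C9 = butenolide O–CH; C10 = CH bearing the methylene-lactone α-carbon C11 (=C13H2).
2. Enabling feature: the C9–C10 bond joins the γ-carbon of the bridging butenolide to the β-carbon of the α-methylene lactone. C9 is the nucleophilic γ-terminus of a 2-silyloxyfuran, and C10–C11–C13 is an SN2′ electrophile if the second lactone is a 3-(bromomethyl)butenolide. Forming this one bond closes the ten-membered ring, sets C9 and C10, and unveils both the butenolide and the exocyclic methylene.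
3. Seco compound 20 is disconnected at the acceptor butenolide (esterification with 2-(bromomethyl)acrylic acid, then RCM), at C3–C4 (B-alkyl Suzuki coupling of vinyl iodide 9 with the vinyl group of 14), and at the donor butenolide (carbonylative lactonisation).
4. Both halves come from one enynol, (S)-7: the C1 and C6 carbinols are homochiral, and OH-directed Red-Al/I2 gives either vinyl iodide depending on which hydroxyl is free.
5. Ring order: donor butenolide (step 8), acceptor butenolide (step 12), ten-membered carbocycle (step 13, last). Endgame: TBS to isobutyrate exchange at C6, then PMB removal.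

Key step: step 13

Remark: the lipase in step 3 is assumed to follow the Kazlauskas rule (alkynyl = large, vinyl = medium), so the (R)-alcohol is acylated and (S)-7 is recovered. CIP descriptors in names refer to the compound named; C1–C13 are the locants defined above.

**Route**

Step 1
Reactants: 1 prop-2-yn-1-ol
Product: 3 1-methoxy-4-[(prop-2-yn-1-yloxy)methyl]benzene (PMB propargyl ether), via sodium prop-2-yn-1-olate 2 (not isolated)
Conditions: NaH, THF, 0 °C; then PMBCl, Bu4NI (cat.), rt
Reagents that add atoms: 4-methoxybenzyl chloride, COc1ccc(CCl)cc1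
Why: Williamson ether synthesis, in which the primary alkoxide 2 displaces chloride from the benzylic halide under iodide catalysis.

Step 2
Reactants: 3 PMB propargyl ether; 4 acrolein
Product: 6 rac-6-[(4-methoxybenzyl)oxy]hex-1-en-4-yn-3-ol, via lithium acetylide 5 (not isolated)
Conditions: n-BuLi, THF, −78 °C; then acrolein, −78 °C; aq. NH4Cl
Reagents that add atoms: none
Why: 1,2-addition of a lithium acetylide to the enal carbonyl at low temperature; the carbinol centre forms racemic and is resolved in step 3.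

Step 3
Reactants: 6 rac-enynol
Product: 7 (3S)-6-[(4-methoxybenzyl)oxy]hex-1-en-4-yn-3-ol
Conditions: Amano lipase PS, vinyl acetate, MTBE, 30 °C, run slightly past half conversion; chromatography
Reagents that add atoms: none
Why: Lipase-catalysed kinetic resolution by transesterification, expected to acylate the R enantiomer (Kazlauskas rule) and leave the S alcohol, whose configuration becomes that of both C1 and C6.

Step 4
Reactants: 7 (S)-enynol
Product: 9 (3S,4Z)-5-iodo-6-[(4-methoxybenzyl)oxy]hexa-1,4-dien-3-ol, via cyclic alkenylaluminate 8 (not isolated)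
Conditions: Red-Al, THF, −20 → 0 °C; EtOAc; then I2, THF, −78 °C; aq. Na2S2O3/Rochelle salt
Reagents that add atoms: iodine, II
Why: Hydroxyl-directed trans-hydroalumination of a propargylic alcohol puts hydride on the proximal and aluminium on the distal alkyne carbon (five-membered alkoxyaluminate 8), and iodinolysis with retention gives the (Z)-γ-iodo allylic alcohol with iodine cis to C1.

Step 5
Reactants: 7 (S)-enynol
Product: 10 tert-butyl({(3S)-6-[(4-methoxybenzyl)oxy]hex-1-en-4-yn-3-yl}oxy)dimethylsilane
Conditions: TBSCl, imidazole, DMF, rt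
Reagents that add atoms: tert-butyldimethylsilyl chloride, CC(C)(C)[Si](C)(C)Cl
Why: Standard silylation of a secondary alcohol; the C6 oxygen stays masked as a poor leaving group until after the key step.

Step 6
Reactants: 10 TBS ether
Product: 11 (4S)-4-[(tert-butyldimethylsilyl)oxy]hex-5-en-2-yn-1-ol
Conditions: DDQ, CH2Cl2/pH 7 buffer, 0 °C → rt
Reagents that add atoms: none
Why: Oxidative PMB cleavage by DDQ leaves the TBS ether, alkyne and vinyl group untouched and frees the primary propargylic OH as the new directing group.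

Step 7
Reactants: 11 alkynol
Product: 13 (2Z,4S)-4-[(tert-butyldimethylsilyl)oxy]-3-iodohexa-2,5-dien-1-ol, via cyclic alkenylaluminate 12 (not isolated)
Conditions: Red-Al, THF, −20 °C; EtOAc; then I2, THF, −78 °C; aq. Na2S2O3/Rochelle salt
Reagents that add atoms: iodine, II
Why: The same hydroxyl-directed trans-hydroalumination/iodinolysis as step 4, now steered by the primary OH so that iodine lands on C7 cis to the CH2OH group; low temperature suppresses β-elimination of the silyloxy group.

Step 8
Reactants: 13 vinyl iodide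
Product: 14 3-{(1S)-1-[(tert-butyldimethylsilyl)oxy]prop-2-en-1-yl}furan-2(5H)-one
Conditions: PdCl2(PPh3)2 (5 mol %), CO (1 atm), K2CO3, THF, rt
Reagents that add atoms: carbon monoxide, [C-]#[O+]
Why: Palladium-catalysed carbonylative lactonisation of a (Z)-γ-iodo allylic alcohol (oxidative addition, CO insertion, capture of the acyl–Pd by the cis hydroxyl) gives the α-substituted butenolide.

Step 9
Reactants: 14 butenolide; 9 vinyl iodide
Product: 16 3-[(1S,4E,6S)-1-(tert-butyldimethylsilyloxy)-6-hydroxy-4-{[(4-methoxybenzyl)oxy]methyl}octa-4,7-dien-1-yl]furan-2(5H)-one, via B-alkyl-9-BBN borane 15 (not isolated)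
Conditions: 9-BBN, THF, 0 °C → rt; then 9, Pd(dppf)Cl2 (5 mol %), AsPh3, aq. K3PO4, DMF, rt
Reagents that add atoms: none
Why: B-alkyl Suzuki–Miyaura coupling, in which 9-BBN hydroborates only the terminal alkene of 14 and the borane couples with the vinyl iodide with retention, so C4 ends up cis to C1 (ring-cis C2=C3).

Step 10
Reactants: 16 allylic alcohol; 17 2-(bromomethyl)acrylic acid
Product: 18 (3S,4E,8S)-8-(tert-butyldimethylsilyloxy)-5-{[(4-methoxybenzyl)oxy]methyl}-8-(2-oxo-2,5-dihydrofuran-3-yl)octa-1,4-dien-3-yl 2-(bromomethyl)acrylate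
Conditions: DCC, DMAP (10 mol %), CH2Cl2, −20 → 0 °C
Reagents that add atoms: none
Why: Steglich esterification of the secondary bis-allylic alcohol, kept cold with little DMAP because the 2-(bromomethyl)acrylate is an SN2′ electrophile.

Step 11
Reactants: 18 ester
Product: 19 (3S,4E,8S)-8-(tert-butyldimethylsilyloxy)-5-{[(4-methoxybenzyl)oxy]methyl}-8-{2-[(triisopropylsilyl)oxy]furan-3-yl}octa-1,4-dien-3-yl 2-(bromomethyl)acrylate
Conditions: TIPSOTf, i-Pr2NEt, CH2Cl2, 0 °C
Reagents that add atoms: triisopropylsilyl triflate, CC(C)[Si](C(C)C)(C(C)C)OS(=O)(=O)C(F)(F)F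
Why: Soft enolisation/O-silylation of a butenolide to the 2-silyloxyfuran; only the donor butenolide has γ-hydrogens, and it is done before the acceptor butenolide exists because that ring would enolise at C1.

Step 12
Reactants: 19 diene ester
Product: 20 (5R)-3-(bromomethyl)-5-[(1E,5S)-5-(tert-butyldimethylsilyloxy)-2-{[(4-methoxybenzyl)oxy]methyl}-5-{2-[(triisopropylsilyl)oxy]furan-3-yl}pent-1-en-1-yl]furan-2(5H)-one
Conditions: Grubbs II (10 mol %), CH2Cl2 (5 mM), 40 °C
Reagents that add atoms: none
Why: Ring-closing metathesis of an allylic 2-substituted acrylate to a 3-substituted butenolide; the alkylidene loads on the only monosubstituted vinyl group, the trisubstituted C2=C3 olefin and the aromatic silyloxyfuran stay out, and C1 is untouched because no base is present.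

Step 13
Reactants: 20 seco compound
Product: 22 tricyclic dilactone (1R,6S,9R,10S) with C6–OTBS and C3–CH2OPMB, via silyl ketene acetal 21 (not isolated)
Conditions: TIPSOTf (0.2 equiv), 2,6-di-tert-butyl-4-methylpyridine (0.3 equiv), CH2Cl2, −78 → −20 °C, 20 added by syringe pump (1 mM final); Et3N, aq. NaHCO3
Reagents that add atoms: none
Why: Proposed new method: TIPSOTf silylates the carbonyl of the 3-(bromomethyl)butenolide, the tethered 2-silyloxyfuran attacks C10 through its γ-carbon C9, and the β-bromo silyl ketene acetal 21 expels i-Pr3SiBr to give the exocyclic methylene while the furan collapses to the butenolide (net intramolecular vinylogous Mukaiyama SN2′ alkylation with the Lewis acid turned over); the closest known reactions are intermolecular vinylogous Mukaiyama–Michael additions of 2-silyloxyfurans to unsaturated carbonyl compounds and SN2′ substitutions of 2-(halomethyl)acrylates and Morita–Baylis–Hillman acetates by silyloxyfurans. The ten-membered ring closes by 10-exo-trig attack on C10=C11, with C7–C9 of the furan and the ring-cis C2=C3 olefin already planar, and C7=C8 ends up trans within the ring as the target requires. C10 is set by C1: C9 adds to the butenolide face anti to the C2 branch, the usual sense for 5-substituted furanones and the only staggered trajectory for the tether, which gives the trans-fused lactone. C9 is set by C6: A(1,3) strain with the OTIPS group holds H6 in the furan plane, so the C5 tether leaves from one furan face (OTBS on the other) and the acceptor is delivered to that face, which corresponds to 9R. The step needs γ- over α-attack of the furan (C7 is substituted, C9 is free), SN2′ at C10 over SN2 at C13 (carbonyl activation, no halophilic metal), and cyclisation over oligomerisation (high dilution, slow addition, catalytic Lewis acid).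

Step 14
Reactants: 22 tricyclic TBS ether
Product: 23 tricyclic C6 alcohol (1R,6S,9R,10S) with C3–CH2OPMB
Conditions: HF·pyridine, pyridine, THF, 0 °C → rt
Reagents that add atoms: none
Why: Fluoride-mediated cleavage of the secondary TBS ether under buffered conditions that should spare the PMB ether, both lactones and the exocyclic methylene.

Step 15
Reactants: 23 C6 alcohol; 24 isobutyryl chloride
Product: 25 tricyclic C6 isobutyrate (1R,6S,9R,10S) with C3–CH2OPMB
Conditions: pyridine, DMAP (cat.), CH2Cl2, 0 °C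
Reagents that add atoms: none
Why: Acylation of the secondary allylic alcohol with an acid chloride; the C6–O bond is not touched, so configuration is retained.

Step 16
Reactants: 25 PMB ether
Product: 26 target CNP0322767.4
Conditions: DDQ, CH2Cl2/pH 7 buffer, 0 °C
Reagents that add atoms: none
Why: DDQ-mediated oxidative removal of the PMB ether under buffered, non-basic conditions that spare the Michael-acceptor lactones and the isobutyrate.

**Compound list**

1 | prop-2-yn-1-ol | C#CCO | starting material
2 | sodium prop-2-yn-1-olate (not isolated) | [Na+].[O-]CC#C | intermediate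
3 | 1-methoxy-4-[(prop-2-yn-1-yloxy)methyl]benzene | C#CCOCc1ccc(OC)cc1 | intermediate
4 | acrolein | C=CC=O | starting material
5 | {3-[(4-methoxybenzyl)oxy]prop-1-yn-1-yl}lithium (not isolated) | [Li]C#CCOCc1ccc(OC)cc1 | intermediate
6 | rac-6-[(4-methoxybenzyl)oxy]hex-1-en-4-yn-3-ol | OC(C=C)C#CCOCc1ccc(OC)cc1 | intermediate
7 | (3S)-6-[(4-methoxybenzyl)oxy]hex-1-en-4-yn-3-ol | O[C@@H](C=C)C#CCOCc1ccc(OC)cc1 | intermediate
8 | sodium cyclic alkoxy(alkenyl)bis(2-methoxyethoxy)aluminate from 7, Al on O1 and C3 (not isolated) | [Na+].COCCO[Al-]1(OCCOC)O[C@@H](C=C)C=C1COCc1ccc(OC)cc1 | intermediate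
9 | (3S,4Z)-5-iodo-6-[(4-methoxybenzyl)oxy]hexa-1,4-dien-3-ol | O[C@@H](C=C)/C=C(\I)COCc1ccc(OC)cc1 | intermediate
10 | tert-butyl({(3S)-6-[(4-methoxybenzyl)oxy]hex-1-en-4-yn-3-yl}oxy)dimethylsilane | CC(C)(C)[Si](C)(C)O[C@@H](C=C)C#CCOCc1ccc(OC)cc1 | intermediate
11 | (4S)-4-[(tert-butyldimethylsilyl)oxy]hex-5-en-2-yn-1-ol | CC(C)(C)[Si](C)(C)O[C@@H](C=C)C#CCO | intermediate
12 | sodium cyclic alkoxy(alkenyl)bis(2-methoxyethoxy)aluminate from 11, Al on O9 and C7 (not isolated) | [Na+].COCCO[Al-]1(OCCOC)OCC=C1[C@@H](O[Si](C)(C)C(C)(C)C)C=C | intermediate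
13 | (2Z,4S)-4-[(tert-butyldimethylsilyl)oxy]-3-iodohexa-2,5-dien-1-ol | OC/C=C(\I)[C@@H](O[Si](C)(C)C(C)(C)C)C=C | intermediate
14 | 3-{(1S)-1-[(tert-butyldimethylsilyl)oxy]prop-2-en-1-yl}furan-2(5H)-one | O=C1OCC=C1[C@@H](O[Si](C)(C)C(C)(C)C)C=C | intermediate
15 | 3-{(1S)-3-(9-borabicyclo[3.3.1]nonan-9-yl)-1-[(tert-butyldimethylsilyl)oxy]propyl}furan-2(5H)-one (not isolated) | O=C1OCC=C1[C@@H](O[Si](C)(C)C(C)(C)C)CCB2C3CCCC2CCC3 | intermediate
16 | 3-[(1S,4E,6S)-1-(tert-butyldimethylsilyloxy)-6-hydroxy-4-{[(4-methoxybenzyl)oxy]methyl}octa-4,7-dien-1-yl]furan-2(5H)-one | O[C@@H](C=C)/C=C(/COCc1ccc(OC)cc1)CC[C@H](O[Si](C)(C)C(C)(C)C)C2=CCOC2=O | intermediate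
17 | 2-(bromomethyl)acrylic acid | C=C(CBr)C(=O)O | starting material
18 | (3S,4E,8S)-8-(tert-butyldimethylsilyloxy)-5-{[(4-methoxybenzyl)oxy]methyl}-8-(2-oxo-2,5-dihydrofuran-3-yl)octa-1,4-dien-3-yl 2-(bromomethyl)acrylate | C=C(CBr)C(=O)O[C@@H](C=C)/C=C(/COCc1ccc(OC)cc1)CC[C@H](O[Si](C)(C)C(C)(C)C)C2=CCOC2=O | intermediate
19 | (3S,4E,8S)-8-(tert-butyldimethylsilyloxy)-5-{[(4-methoxybenzyl)oxy]methyl}-8-{2-[(triisopropylsilyl)oxy]furan-3-yl}octa-1,4-dien-3-yl 2-(bromomethyl)acrylate | C=C(CBr)C(=O)O[C@@H](C=C)/C=C(/COCc1ccc(OC)cc1)CC[C@H](O[Si](C)(C)C(C)(C)C)c2ccoc2O[Si](C(C)C)(C(C)C)C(C)C | intermediate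
20 | (5R)-3-(bromomethyl)-5-[(1E,5S)-5-(tert-butyldimethylsilyloxy)-2-{[(4-methoxybenzyl)oxy]methyl}-5-{2-[(triisopropylsilyl)oxy]furan-3-yl}pent-1-en-1-yl]furan-2(5H)-one | O=C1O[C@@H](C=C1CBr)/C=C(/COCc2ccc(OC)cc2)CC[C@H](O[Si](C)(C)C(C)(C)C)c3ccoc3O[Si](C(C)C)(C(C)C)C(C)C | intermediate
21 | ring-closed O-triisopropylsilyl ketene acetal of the C1/C10 lactone bearing C11–CH2Br (not isolated) | BrCC1=C(O[Si](C(C)C)(C(C)C)C(C)C)O[C@@H]2/C=C(/COCc4ccc(OC)cc4)CC[C@H](O[Si](C)(C)C(C)(C)C)C3=C[C@@H](OC3=O)[C@@H]12 | intermediate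
22 | tricyclic dilactone (1R,6S,9R,10S): ten-membered carbocycle with trans-fused α-methylene-γ-lactone at C1/C10, butenolide bridging C7–C9, C6–OTBS, C3–CH2OPMB | C=C1C(=O)O[C@@H]2/C=C(/COCc4ccc(OC)cc4)CC[C@H](O[Si](C)(C)C(C)(C)C)C3=C[C@@H](OC3=O)[C@@H]12 | intermediate
23 | tricyclic dilactone (1R,6S,9R,10S) with free C6–OH and C3–CH2OPMB | C=C1C(=O)O[C@@H]2/C=C(/COCc4ccc(OC)cc4)CC[C@H](O)C3=C[C@@H](OC3=O)[C@@H]12 | intermediate
24 | isobutyryl chloride | CC(C)C(Cl)=O | starting material
25 | tricyclic dilactone (1R,6S,9R,10S) with C6 isobutyrate and C3–CH2OPMB | C=C1C(=O)O[C@@H]2/C=C(/COCc4ccc(OC)cc4)CC[C@H](OC(=O)C(C)C)C3=C[C@@H](OC3=O)[C@@H]12 | intermediate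
26 | CNP0322767.4 (1R,6S,9R,10S; C2=C3 ring-cis, E by CIP) | C=C1C(=O)O[C@@H]2/C=C(/CO)CC[C@H](OC(=O)C(C)C)C3=C[C@@H](OC3=O)[C@@H]12 | target

**Step count**

Total: 16 steps. Longest linear sequence: 15 steps (steps 1–3 and 5–16; step 4 is a one-step branch from 7).

**Steps most likely to fail, with fallbacks**

Step 13 (Proposed new method). What may go wrong: oligomerisation outrunning the ten-membered ring closure; Lewis-acid ionisation of the C6 silyloxy group next to the electron-rich silyloxyfuran; or attack on the wrong furan face at C9. Fallback with known reaction types (oxidation of 2-silyloxyfurans to γ-hydroxybutenolides; indium-mediated Barbier allylation of aldehydes with 3-(bromomethyl)furanones; Barbier macrocyclisation to ten-membered carbocycles): set out from 20 and oxidise the silyloxyfuran with dimethyldioxirane (acetone/CH2Cl2, −78 °C, aqueous work-up) to the γ-hydroxybutenolide F1. Treat F1 with indium powder in THF/H2O at high dilution. The allylindium formed at C13 adds through C10 to the open formyl-acrylate tautomer of the hydroxybutenolide, and the hydroxy acid relactonises. This polarity-reversed closure of the same C9–C10 bond comes back to the route at 22; its C9/C10 sense would be set in a cyclic allylmetal transition state and would have to be checked.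

Step 12. What may go wrong: slow ring closure at the hindered, electron-poor 2-(bromomethyl)acrylate with catalyst decay, or ruthenium-induced loss of the allylic bromide. Fallback: set out from 16 and acylate with acryloyl chloride/i-Pr2NEt (−78 °C) to the acrylate F2. Silylate as in step 11 to the silyloxyfuran acrylate F3, and close the unsubstituted acrylate by RCM (Grubbs II, rt to 40 °C) to the plain acceptor butenolide F4. Run the step-13 macrocyclisation on F4, trapping the silyl ketene acetal in the same flask with Eschenmoser's salt (CH2=NMe2+ I−) to give the C11 Mannich base F5. Quaternise with MeI to the methiodide F6 and eliminate with aq. NaHCO3. This supplies C13 as a third component and comes back to the route at 22.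

Step 9. What may go wrong: base-induced degradation of butenolide 14 under aqueous phosphate (γ-deprotonation, then loss of silanolate), or protodeboronation of 15. Fallback: set out from 11 and 9 and move the coupling ahead of butenolide formation. Hydroborate the vinyl group of 11 with 9-BBN (one extra equivalent for the OH) and couple with 9 under the same palladium conditions to the enyne diol F7. Apply Red-Al/I2 (directed by the propargylic OH) to give the iodo diene diol F8, and carbonylate (PdCl2(PPh3)2, CO, K2CO3) so that the butenolide forms last. This comes back to the route at 16.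

**Further compounds**

F1 | step 13 | (5R)-3-(bromomethyl)-5-[(1E,5S)-5-(tert-butyldimethylsilyloxy)-5-(5-hydroxy-2-oxo-2,5-dihydrofuran-3-yl)-2-{[(4-methoxybenzyl)oxy]methyl}pent-1-en-1-yl]furan-2(5H)-one (C9 epimers) | O=C1O[C@@H](C=C1CBr)/C=C(/COCc2ccc(OC)cc2)CC[C@H](O[Si](C)(C)C(C)(C)C)C3=CC(O)OC3=O
F2 | step 12 | (3S,4E,8S)-8-(tert-butyldimethylsilyloxy)-5-{[(4-methoxybenzyl)oxy]methyl}-8-(2-oxo-2,5-dihydrofuran-3-yl)octa-1,4-dien-3-yl acrylate | C=CC(=O)O[C@@H](C=C)/C=C(/COCc1ccc(OC)cc1)CC[C@H](O[Si](C)(C)C(C)(C)C)C2=CCOC2=O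
F3 | step 12 | (3S,4E,8S)-8-(tert-butyldimethylsilyloxy)-5-{[(4-methoxybenzyl)oxy]methyl}-8-{2-[(triisopropylsilyl)oxy]furan-3-yl}octa-1,4-dien-3-yl acrylate | C=CC(=O)O[C@@H](C=C)/C=C(/COCc1ccc(OC)cc1)CC[C@H](O[Si](C)(C)C(C)(C)C)c2ccoc2O[Si](C(C)C)(C(C)C)C(C)C
F4 | step 12 | (5S)-5-[(1E,5S)-5-(tert-butyldimethylsilyloxy)-2-{[(4-methoxybenzyl)oxy]methyl}-5-{2-[(triisopropylsilyl)oxy]furan-3-yl}pent-1-en-1-yl]furan-2(5H)-one | O=C1O[C@@H](C=C1)/C=C(/COCc2ccc(OC)cc2)CC[C@H](O[Si](C)(C)C(C)(C)C)c3ccoc3O[Si](C(C)C)(C(C)C)C(C)C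
F5 | step 12 | tricyclic dilactone as 22 but with C11 saturated and bearing CH2NMe2 (C11 epimers) | CN(C)CC1C(=O)O[C@@H]2/C=C(/COCc4ccc(OC)cc4)CC[C@H](O[Si](C)(C)C(C)(C)C)C3=C[C@@H](OC3=O)[C@@H]12
F6 | step 12 | trimethylammonium iodide (methiodide) of F5 | C[N+](C)(C)CC1C(=O)O[C@@H]2/C=C(/COCc4ccc(OC)cc4)CC[C@H](O[Si](C)(C)C(C)(C)C)C3=C[C@@H](OC3=O)[C@@H]12.[I-]
F7 | step 9 | (4S,7E,9S)-4-(tert-butyldimethylsilyloxy)-7-{[(4-methoxybenzyl)oxy]methyl}undeca-7,10-dien-2-yne-1,9-diol | O[C@@H](C=C)/C=C(/COCc1ccc(OC)cc1)CC[C@H](O[Si](C)(C)C(C)(C)C)C#CCO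
F8 | step 9 | (2Z,4S,7E,9S)-4-(tert-butyldimethylsilyloxy)-3-iodo-7-{[(4-methoxybenzyl)oxy]methyl}undeca-2,7,10-triene-1,9-diol | O[C@@H](C=C)/C=C(/COCc1ccc(OC)cc1)CC[C@H](O[Si](C)(C)C(C)(C)C)/C(I)=C/CO
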